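**Retrosynthetic overview**
1. Target ⇐ desilylation/deketalisation of 30 ⇐ (E)-enol ester by C–O coupling of alkenyl trifluoroborate 29 with 3-methylbut-2-enoic acid ⇐ Takai–Utimoto olefination of ring aldehyde 27.
2. C2 hydroxymethyl ⇐ α-iodination/Stille coupling of cycloheptenone 24; the seven-membered ring ⇐ ring-closing metathesis (RCM) of diene diol 21.
3. 21 ⇐ lactol 20 ⇐ trans γ-lactone 19 ⇐ syn γ-nitro aldehyde 17 ⇐ intermolecular amine-catalysed Michael addition of aldehyde 11 to nitroalkene 16 (C6–C7 bond, both stereocentres).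
4. 11 ⇐ (S)-3-allyl-3-methylcyclohexanone 4 (asymmetric conjugate methylation, ring cleavage, CBS reduction); 16 ⇐ dioxolane ester 12 + nitromethane.
5. Ring order: the six-membered ring of the starting material is cleaved (step 4); a γ-lactone is formed (step 14) and opened again (steps 15–16); the seven-membered carbocycle is closed last (step 17).

Conventions: ring numbering C1 = ring C=O, C2 = CH2OH-bearing alkene carbon, C5 = quaternary carbon, C6 = carbon bearing the enol ester arm, C7 = carbon bearing the 2-oxopropyl arm. The target is (5S,6S,7R) with an (R) side-chain carbinol. TBS = tert-butyldimethylsilyl; Bpin = 4,4,5,5-tetramethyl-1,3,2-dioxaborolan-2-yl; Diox = (2-methyl-1,3-dioxolan-2-yl)methyl; Sc = (3R)-3-(TBSO)-4-methylpent-4-en-1-yl; Q = (4S,7R)-7-(TBSO)-4,8-dimethylnona-1,8-dien-4-yl.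

**Route**

Step 1
Reactants: 1 3-ethoxycyclohex-2-en-1-one
Product: 3 3-(prop-2-en-1-yl)cyclohex-2-en-1-one, via tertiary allylic alcohol 2 (not isolated)
Conditions: CH2=CHCH2MgBr, THF, 0 °C; then 1 M HCl, 0 °C → rt
Reagents that add atoms: allylmagnesium bromide C=CC[Mg]Br; water O
Why: Stork–Danheiser sequence: 1,2-addition to the vinylogous ester, then acid-mediated allylic transposition/hydrolysis gives the 3-substituted enone (no stereocentre).

Step 2
Reactants: 3 3-(prop-2-en-1-yl)cyclohex-2-en-1-one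
Product: 4 (3S)-3-methyl-3-(prop-2-en-1-yl)cyclohexan-1-one
Conditions: Me3Al, copper thiophene-2-carboxylate CuO2CC4H3S (2 mol %), (R,R)-O,O′-(biphenyl-2,2′-diyl) N,N-bis(1-phenylethyl)phosphoramidite (4 mol %), Et2O, −30 °C; aq. HCl
Reagents that add atoms: trimethylaluminium C[Al](C)C
Why: Copper-catalysed asymmetric conjugate addition to the β,β-disubstituted enone sets the quaternary centre (future C5) as S; the ligand antipode to use is the one that gives (R)-3-ethyl-3-methylcyclohexanone from 3-ethylcyclohex-2-enone and Me3Al, since methyl delivery to that same face gives S here.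

Step 3
Reactants: 4 (3S)-3-methyl-3-(prop-2-en-1-yl)cyclohexan-1-one
Product: 5 (5S)-2-hydroxy-5-methyl-5-(prop-2-en-1-yl)cyclohexan-1-one (C2 epimers)
Conditions: KN(SiMe3)2, THF, −78 °C; 3-phenyl-2-(phenylsulfonyl)oxaziridine, −78 °C; aq. NH4Cl
Reagents that add atoms: 3-phenyl-2-(phenylsulfonyl)oxaziridine O=S(=O)(N1OC1c1ccccc1)c1ccccc1
Why: Enolisation occurs away from the neopentyl CH2 and Davis oxaziridine hydroxylation of the enolate gives the α-ketol; the new carbinol centre is destroyed in step 4.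

Step 4
Reactants: 5 (5S)-2-hydroxy-5-methyl-5-(prop-2-en-1-yl)cyclohexan-1-one
Product: 6 methyl (3S)-3-methyl-3-(3-oxopropyl)hex-5-enoate
Conditions: Pb(OAc)4, MeOH/PhMe (1:1), 0 °C
Reagents that add atoms: methanol CO
Why: Criegee-type cleavage of the α-ketol (as its methanol hemiketal) opens the ring to a methyl ester and an aldehyde, differentiating the two arms on the quaternary carbon without touching the alkene.

Step 5
Reactants: 6 methyl (3S)-3-methyl-3-(3-oxopropyl)hex-5-enoate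
Product: 7 methyl (3S)-3-(3-hydroxy-4-methylpent-4-en-1-yl)-3-methylhex-5-enoate (carbinol epimers)
Conditions: CH2=C(CH3)MgBr, THF, −78 °C; aq. NH4Cl
Reagents that add atoms: isopropenylmagnesium bromide C=C(C)[Mg]Br
Why: Grignard 1,2-addition is chemoselective for the aldehyde over the hindered methyl ester at −78 °C; the carbinol mixture is erased in step 6.

Step 6
Reactants: 7 methyl (3S)-3-(3-hydroxy-4-methylpent-4-en-1-yl)-3-methylhex-5-enoate
Product: 8 methyl (3S)-3-methyl-3-(4-methyl-3-oxopent-4-en-1-yl)hex-5-enoate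
Conditions: Dess–Martin periodinane, NaHCO3, CH2Cl2, 0 °C → rt
Reagents that add atoms: none
Why: Dess–Martin oxidation of the allylic alcohol gives the isopropenyl ketone needed for catalyst-controlled reduction.

Step 7
Reactants: 8 methyl (3S)-3-methyl-3-(4-methyl-3-oxopent-4-en-1-yl)hex-5-enoate
Product: 9 methyl (3S)-3-[(3R)-3-hydroxy-4-methylpent-4-en-1-yl]-3-methylhex-5-enoate
Conditions: (S)-2-methyl-CBS-oxazaborolidine (20 mol %), catecholborane, PhMe, −78 °C; MeOH, aq. Na2CO3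
Reagents that add atoms: none
Why: Corey–Bakshi–Shibata reduction: the isopropenyl group acts as the large substituent, so the (S)-catalyst gives the (R)-allylic alcohol, and catecholborane leaves the ester and alkenes intact.

Step 8
Reactants: 9 methyl (3S)-3-[(3R)-3-hydroxy-4-methylpent-4-en-1-yl]-3-methylhex-5-enoate
Product: 10 methyl (3S)-3-methyl-3-Sc-hex-5-enoate
Conditions: TBSCl, imidazole, DMF, rt
Reagents that add atoms: tert-butyldimethylsilyl chloride CC(C)(C)[Si](C)(C)Cl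
Why: Silyl ether formation protects the allylic alcohol for the organometallic, hydride and oxidation steps ahead.

Step 9
Reactants: 10 methyl (3S)-3-methyl-3-Sc-hex-5-enoate
Product: 11 (3S,6R)-6-(TBSO)-3,7-dimethyl-3-(prop-2-en-1-yl)oct-7-enal
Conditions: iBu2AlH (1.05 equiv), CH2Cl2, −78 °C; aq. potassium sodium tartrate KNaC4H4O6
Reagents that add atoms: none
Why: Partial ester reduction stops at the tetrahedral aluminate at −78 °C and releases the aldehyde on work-up.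

Step 10
Reactants: 12 ethyl 2-(2-methyl-1,3-dioxolan-2-yl)acetate
Product: 13 2-(2-methyl-1,3-dioxolan-2-yl)acetaldehyde
Conditions: iBu2AlH, CH2Cl2, −78 °C; aq. potassium sodium tartrate KNaC4H4O6
Reagents that add atoms: none
Why: Partial ester reduction at −78 °C gives the aldehyde with the ketone masked as its dioxolane.

Step 11
Reactants: 13 2-(2-methyl-1,3-dioxolan-2-yl)acetaldehyde
Product: 14 1-(2-methyl-1,3-dioxolan-2-yl)-3-nitropropan-2-ol (racemic)
Conditions: CH3NO2 (5 equiv), KOtBu (10 mol %), THF/tBuOH, 0 °C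
Reagents that add atoms: nitromethane C[N+](=O)[O-]
Why: Henry (nitroaldol) addition of nitromethane to the aldehyde under catalytic base.

Step 12
Reactants: 14 1-(2-methyl-1,3-dioxolan-2-yl)-3-nitropropan-2-ol
Product: 16 2-methyl-2-[(2E)-3-nitroprop-2-en-1-yl]-1,3-dioxolane, via nitro mesylate 15 (not isolated)
Conditions: MsCl, iPr2NEt, CH2Cl2, −20 → 0 °C
Reagents that add atoms: none
Why: Mesylation and E1cB elimination give the conjugated nitroalkene in its thermodynamically preferred E geometry.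

Step 13
Reactants: 11 (3S,6R)-6-(TBSO)-3,7-dimethyl-3-(prop-2-en-1-yl)oct-7-enal; 16 2-methyl-2-[(2E)-3-nitroprop-2-en-1-yl]-1,3-dioxolane
Product: 18 (2S,3R)-2-Q-3-Diox-4-nitrobutan-1-ol, via syn γ-nitro aldehyde 17 (not isolated)
Conditions: 16 (2 equiv), (S)-α,α-diphenylprolinol trimethylsilyl ether (20 mol %), 4-nitrophenol (20 mol %), PhMe, rt, 48 h; then MeOH, NaBH4, 0 °C
Reagents that add atoms: none
Why: Intermolecular enamine-catalysed Michael addition (Hayashi–Jørgensen type): the (E)-enamine of 11, shielded on one face by the CPh2OSiMe3 group of the (S)-catalyst, adds to the nitroalkene through the synclinal transition state to give the syn adduct with C6 (S) and C7 (R) set together, and reduction in the flask prevents epimerisation of the aldehyde.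

Step 14
Reactants: 18 (2S,3R)-2-Q-3-Diox-4-nitrobutan-1-ol
Product: 19 (3R,4S)-3-Diox-4-Q-oxolan-2-one (trans lactone)
Conditions: NaOH, MeOH/H2O, 0 °C; then Oxone (2KHSO5·KHSO4·K2SO4), Na2HPO4 buffer, 0 °C → rt; NaHSO4 to pH 3
Reagents that add atoms: potassium peroxymonosulfate [K+].[O-]S(=O)(=O)OO
Why: Oxidative Nef reaction of the nitronate takes the primary nitro group to the carboxylic acid, which lactonises to the trans-disubstituted γ-lactone, the thermodynamically favoured arrangement, so C7 is secure.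

Step 15
Reactants: 19 (3R,4S)-3-Diox-4-Q-oxolan-2-one
Product: 20 (3R,4S)-3-Diox-4-Q-oxolan-2-ol (anomers)
Conditions: iBu2AlH, CH2Cl2, −78 °C; aq. potassium sodium tartrate KNaC4H4O6
Reagents that add atoms: none
Why: Partial reduction of the lactone at −78 °C gives the lactol.

Step 16
Reactants: 20 (3R,4S)-3-Diox-4-Q-oxolan-2-ol
Product: 21 (2S,3R)-2-Q-3-Diox-hex-5-ene-1,4-diol (C4 epimers)
Conditions: CH2=CHMgBr (4 equiv), THF, 0 °C → rt; aq. NH4Cl
Reagents that add atoms: vinylmagnesium bromide C=C[Mg]Br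
Why: The lactol reacts through its open hydroxy aldehyde form in a Grignard 1,2-addition; the new carbinol mixture converges on oxidation in step 18.

Step 17
Reactants: 21 (2S,3R)-2-Q-3-Diox-hex-5-ene-1,4-diol
Product: 22 (5S,6S,7R)-6-(hydroxymethyl)-5-methyl-5-Sc-7-Diox-cyclohept-2-en-1-ol (C1 epimers)
Conditions: second-generation Grubbs catalyst RuCl2(=CHPh)(PCy3)(H2IMes) (5 mol %), CH2Cl2 (5 mM), 40 °C
Reagents that add atoms: none
Why: Ring-closing metathesis between the two monosubstituted alkenes closes the seven-membered ring, while the hindered 1,1-disubstituted isopropenyl group next to the silyl ether does not compete.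

Step 18
Reactants: 22 (5S,6S,7R)-6-(hydroxymethyl)-5-methyl-5-Sc-7-Diox-cyclohept-2-en-1-ol
Product: 24 (5S,6S,7R)-6-formyl-5-methyl-5-Sc-7-Diox-cyclohept-2-en-1-one, via hydroxy enone 23 (not isolated)
Conditions: MnO2, CH2Cl2, rt; filter; then Dess–Martin periodinane, NaHCO3, CH2Cl2, 0 °C
Reagents that add atoms: none
Why: MnO2 oxidises only the allylic alcohol to the enone, which avoids lactol/lactone formation from the 1,4-diol, and buffered Dess–Martin oxidation then converts the primary alcohol into the aldehyde.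

Step 19
Reactants: 24 (5S,6S,7R)-6-formyl-5-methyl-5-Sc-7-Diox-cyclohept-2-en-1-one
Product: 25 (5S,6S,7R)-6-formyl-2-iodo-5-methyl-5-Sc-7-Diox-cyclohept-2-en-1-one
Conditions: I2, pyridine, CH2Cl2, 0 °C → rt
Reagents that add atoms: iodine II
Why: Johnson α-iodination of the enone (pyridine conjugate addition, iodination, elimination) gives the 2-iodoenone without touching the aldehyde or the isolated alkene.

Step 20
Reactants: 25 (5S,6S,7R)-6-formyl-2-iodo-5-methyl-5-Sc-7-Diox-cyclohept-2-en-1-one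
Product: 26 (5S,6S,7R)-6-formyl-2-(hydroxymethyl)-5-methyl-5-Sc-7-Diox-cyclohept-2-en-1-one
Conditions: Bu3SnCH2OH, Pd(PPh3)4 (10 mol %), PhMe, 80 °C
Reagents that add atoms: (tributylstannyl)methanol CCCC[Sn](CO)(CCCC)CCCC
Why: Stille cross-coupling of the α-iodoenone with the hydroxymethyl stannane under neutral conditions installs the C2 hydroxymethyl group.

Step 21
Reactants: 26 (5S,6S,7R)-6-formyl-2-(hydroxymethyl)-5-methyl-5-Sc-7-Diox-cyclohept-2-en-1-one
Product: 27 (5S,6S,7R)-6-formyl-5-methyl-5-Sc-2-[(TBSO)methyl]-7-Diox-cyclohept-2-en-1-one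
Conditions: TBSCl, imidazole, CH2Cl2, 0 °C
Reagents that add atoms: tert-butyldimethylsilyl chloride CC(C)(C)[Si](C)(C)Cl
Why: Silylation of the primary allylic alcohol prevents its O-alkenylation in step 24.

Step 22
Reactants: 27 (5S,6S,7R)-6-formyl-5-methyl-5-Sc-2-[(TBSO)methyl]-7-Diox-cyclohept-2-en-1-one
Product: 28 (5S,6S,7R)-6-[(E)-2-(Bpin)ethenyl]-5-methyl-5-Sc-2-[(TBSO)methyl]-7-Diox-cyclohept-2-en-1-one
Conditions: Cl2CHBpin, CrCl2 (8 equiv), LiI (4 equiv), THF, rt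
Reagents that add atoms: 2-(dichloromethyl)-4,4,5,5-tetramethyl-1,3,2-dioxaborolane ClC(Cl)B1OC(C)(C)C(C)(C)O1
Why: Takai–Utimoto olefination: the gem-dichromium reagent adds to the aldehyde chemoselectively (ketones are inert) and eliminates to give the (E)-alkenyl boronate.

Step 23
Reactants: 28 (5S,6S,7R)-6-[(E)-2-(Bpin)ethenyl]-5-methyl-5-Sc-2-[(TBSO)methyl]-7-Diox-cyclohept-2-en-1-one
Product: 29 potassium trifluoro[(E)-2-{(5S,6S,7R)-5-methyl-1-oxo-5-Sc-2-[(TBSO)methyl]-7-Diox-cyclohept-2-en-6-yl}ethenyl]borate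
Conditions: KHF2 (aq., 5 equiv), MeOH, rt
Reagents that add atoms: potassium hydrogen difluoride [K+].[F-].F
Why: Ligand exchange at boron converts the pinacol ester into the trifluoroborate salt with retention of alkene geometry.

Step 24
Reactants: 29 potassium alkenyltrifluoroborate
Product: 30 (E)-2-{(5S,6S,7R)-5-methyl-1-oxo-5-Sc-2-[(TBSO)methyl]-7-Diox-cyclohept-2-en-6-yl}ethenyl 3-methylbut-2-enoate
Conditions: 3-methylbut-2-enoic acid (3 equiv), CuBr (20 mol %), DMAP (40 mol %), 4 Å MS, O2 (1 atm), CH2Cl2/MeCN, 40 °C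
Reagents that add atoms: 3-methylbut-2-enoic acid CC(C)=CC(=O)O
Why: Chan–Lam-type oxidative C–O coupling of the alkenyl trifluoroborate with the carboxylic acid proceeds with retention and gives the (E)-enol ester.

Step 25
Reactants: 30 protected enol ester
Product: 31 (E)-2-{(5S,6S,7R)-2-(hydroxymethyl)-5-[(3R)-3-hydroxy-4-methylpent-4-en-1-yl]-5-methyl-1-oxo-7-(2-oxopropyl)cyclohept-2-en-6-yl}ethenyl 3-methylbut-2-enoate (target)
Conditions: 48% aq. HF, MeCN/H2O, 0 °C → rt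
Reagents that add atoms: water O
Why: Aqueous HF cleaves both silyl ethers and hydrolyses the dioxolane to the methyl ketone under acid mild enough for the enol ester and the epimerisable C7.

**Compound list**

1 | 3-ethoxycyclohex-2-en-1-one | CCOC1=CC(=O)CCC1 | starting material
2 | 3-ethoxy-1-(prop-2-en-1-yl)cyclohex-2-en-1-ol (racemic, not isolated) | CCOC1=CC(O)(CC=C)CCC1 | intermediate
3 | 3-(prop-2-en-1-yl)cyclohex-2-en-1-one | C=CCC1=CC(=O)CCC1 | intermediate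
4 | (3S)-3-methyl-3-(prop-2-en-1-yl)cyclohexan-1-one | C1C(=O)CCC[C@@]1(C)CC=C | intermediate
5 | (5S)-2-hydroxy-5-methyl-5-(prop-2-en-1-yl)cyclohexan-1-one (C2 epimers) | C1C(=O)C(O)CC[C@@]1(C)CC=C | intermediate
6 | methyl (3S)-3-methyl-3-(3-oxopropyl)hex-5-enoate | O=CCC[C@@](CC(=O)OC)(C)CC=C | intermediate
7 | methyl (3S)-3-(3-hydroxy-4-methylpent-4-en-1-yl)-3-methylhex-5-enoate (carbinol epimers) | C=C(C)C(O)CC[C@@](CC(=O)OC)(C)CC=C | intermediate
8 | methyl (3S)-3-methyl-3-(4-methyl-3-oxopent-4-en-1-yl)hex-5-enoate | C=C(C)C(=O)CC[C@@](CC(=O)OC)(C)CC=C | intermediate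
9 | methyl (3S)-3-[(3R)-3-hydroxy-4-methylpent-4-en-1-yl]-3-methylhex-5-enoate | C=C(C)[C@H](O)CC[C@@](CC(=O)OC)(C)CC=C | intermediate
10 | methyl (3S)-3-[(3R)-3-(TBSO)-4-methylpent-4-en-1-yl]-3-methylhex-5-enoate | C=C(C)[C@H](O[Si](C)(C)C(C)(C)C)CC[C@@](CC(=O)OC)(C)CC=C | intermediate
11 | (3S,6R)-6-(TBSO)-3,7-dimethyl-3-(prop-2-en-1-yl)oct-7-enal | C=C(C)[C@H](O[Si](C)(C)C(C)(C)C)CC[C@@](CC=O)(C)CC=C | intermediate
12 | ethyl 2-(2-methyl-1,3-dioxolan-2-yl)acetate | CCOC(=O)CC1(C)OCCO1 | starting material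
13 | 2-(2-methyl-1,3-dioxolan-2-yl)acetaldehyde | O=CCC1(C)OCCO1 | intermediate
14 | 1-(2-methyl-1,3-dioxolan-2-yl)-3-nitropropan-2-ol (racemic) | [O-][N+](=O)CC(O)CC1(C)OCCO1 | intermediate
15 | 1-(2-methyl-1,3-dioxolan-2-yl)-3-nitropropan-2-yl methanesulfonate (not isolated) | CS(=O)(=O)OC(C[N+](=O)[O-])CC1(C)OCCO1 | intermediate
16 | 2-methyl-2-[(2E)-3-nitroprop-2-en-1-yl]-1,3-dioxolane | [O-][N+](=O)/C=C/CC1(C)OCCO1 | intermediate
17 | (2S,3R)-2-[(4S,7R)-7-(TBSO)-4,8-dimethylnona-1,8-dien-4-yl]-3-[(2-methyl-1,3-dioxolan-2-yl)methyl]-4-nitrobutanal (not isolated) | C=C(C)[C@H](O[Si](C)(C)C(C)(C)C)CC[C@@]([C@@H](C=O)[C@H](C[N+](=O)[O-])CC1(C)OCCO1)(C)CC=C | intermediate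
18 | (2S,3R)-2-[(4S,7R)-7-(TBSO)-4,8-dimethylnona-1,8-dien-4-yl]-3-[(2-methyl-1,3-dioxolan-2-yl)methyl]-4-nitrobutan-1-ol | C=C(C)[C@H](O[Si](C)(C)C(C)(C)C)CC[C@@]([C@@H](CO)[C@H](C[N+](=O)[O-])CC1(C)OCCO1)(C)CC=C | intermediate
19 | (3R,4S)-4-[(4S,7R)-7-(TBSO)-4,8-dimethylnona-1,8-dien-4-yl]-3-[(2-methyl-1,3-dioxolan-2-yl)methyl]oxolan-2-one | C=C(C)[C@H](O[Si](C)(C)C(C)(C)C)CC[C@@]([C@H]1COC(=O)[C@@H]1CC2(C)OCCO2)(C)CC=C | intermediate
20 | (3R,4S)-4-[(4S,7R)-7-(TBSO)-4,8-dimethylnona-1,8-dien-4-yl]-3-[(2-methyl-1,3-dioxolan-2-yl)methyl]oxolan-2-ol (anomers) | C=C(C)[C@H](O[Si](C)(C)C(C)(C)C)CC[C@@]([C@H]1COC(O)[C@@H]1CC2(C)OCCO2)(C)CC=C | intermediate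
21 | (2S,3R)-2-[(4S,7R)-7-(TBSO)-4,8-dimethylnona-1,8-dien-4-yl]-3-[(2-methyl-1,3-dioxolan-2-yl)methyl]hex-5-ene-1,4-diol (C4 epimers) | C=C(C)[C@H](O[Si](C)(C)C(C)(C)C)CC[C@@]([C@@H](CO)[C@H](C(O)C=C)CC1(C)OCCO1)(C)CC=C | intermediate
22 | (5S,6S,7R)-6-(hydroxymethyl)-5-methyl-5-[(3R)-3-(TBSO)-4-methylpent-4-en-1-yl]-7-[(2-methyl-1,3-dioxolan-2-yl)methyl]cyclohept-2-en-1-ol (C1 epimers) | C=C(C)[C@H](O[Si](C)(C)C(C)(C)C)CC[C@@]1(C)CC=CC(O)[C@H](CC2(C)OCCO2)[C@@H]1CO | intermediate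
23 | (5S,6S,7R)-6-(hydroxymethyl)-5-methyl-5-[(3R)-3-(TBSO)-4-methylpent-4-en-1-yl]-7-[(2-methyl-1,3-dioxolan-2-yl)methyl]cyclohept-2-en-1-one (not isolated) | C=C(C)[C@H](O[Si](C)(C)C(C)(C)C)CC[C@@]1(C)CC=CC(=O)[C@H](CC2(C)OCCO2)[C@@H]1CO | intermediate
24 | (5S,6S,7R)-6-formyl-5-methyl-5-[(3R)-3-(TBSO)-4-methylpent-4-en-1-yl]-7-[(2-methyl-1,3-dioxolan-2-yl)methyl]cyclohept-2-en-1-one | C=C(C)[C@H](O[Si](C)(C)C(C)(C)C)CC[C@@]1(C)CC=CC(=O)[C@H](CC2(C)OCCO2)[C@@H]1C=O | intermediate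
25 | (5S,6S,7R)-6-formyl-2-iodo-5-methyl-5-[(3R)-3-(TBSO)-4-methylpent-4-en-1-yl]-7-[(2-methyl-1,3-dioxolan-2-yl)methyl]cyclohept-2-en-1-one | C=C(C)[C@H](O[Si](C)(C)C(C)(C)C)CC[C@@]1(C)CC=C(I)C(=O)[C@H](CC2(C)OCCO2)[C@@H]1C=O | intermediate
26 | (5S,6S,7R)-6-formyl-2-(hydroxymethyl)-5-methyl-5-[(3R)-3-(TBSO)-4-methylpent-4-en-1-yl]-7-[(2-methyl-1,3-dioxolan-2-yl)methyl]cyclohept-2-en-1-one | C=C(C)[C@H](O[Si](C)(C)C(C)(C)C)CC[C@@]1(C)CC=C(CO)C(=O)[C@H](CC2(C)OCCO2)[C@@H]1C=O | intermediate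
27 | (5S,6S,7R)-6-formyl-5-methyl-5-[(3R)-3-(TBSO)-4-methylpent-4-en-1-yl]-2-[(TBSO)methyl]-7-[(2-methyl-1,3-dioxolan-2-yl)methyl]cyclohept-2-en-1-one | C=C(C)[C@H](O[Si](C)(C)C(C)(C)C)CC[C@@]1(C)CC=C(CO[Si](C)(C)C(C)(C)C)C(=O)[C@H](CC2(C)OCCO2)[C@@H]1C=O | intermediate
28 | (5S,6S,7R)-6-[(E)-2-(Bpin)ethenyl]-5-methyl-5-[(3R)-3-(TBSO)-4-methylpent-4-en-1-yl]-2-[(TBSO)methyl]-7-[(2-methyl-1,3-dioxolan-2-yl)methyl]cyclohept-2-en-1-one | C=C(C)[C@H](O[Si](C)(C)C(C)(C)C)CC[C@@]1(C)CC=C(CO[Si](C)(C)C(C)(C)C)C(=O)[C@H](CC2(C)OCCO2)[C@@H]1/C=C/B3OC(C)(C)C(C)(C)O3 | intermediate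
29 | potassium trifluoro[(E)-2-{(5S,6S,7R)-5-methyl-1-oxo-5-[(3R)-3-(TBSO)-4-methylpent-4-en-1-yl]-2-[(TBSO)methyl]-7-[(2-methyl-1,3-dioxolan-2-yl)methyl]cyclohept-2-en-6-yl}ethenyl]borate | C=C(C)[C@H](O[Si](C)(C)C(C)(C)C)CC[C@@]1(C)CC=C(CO[Si](C)(C)C(C)(C)C)C(=O)[C@H](CC2(C)OCCO2)[C@@H]1/C=C/[B-](F)(F)F.[K+] | intermediate
30 | (E)-2-{(5S,6S,7R)-5-methyl-1-oxo-5-[(3R)-3-(TBSO)-4-methylpent-4-en-1-yl]-2-[(TBSO)methyl]-7-[(2-methyl-1,3-dioxolan-2-yl)methyl]cyclohept-2-en-6-yl}ethenyl 3-methylbut-2-enoate | C=C(C)[C@H](O[Si](C)(C)C(C)(C)C)CC[C@@]1(C)CC=C(CO[Si](C)(C)C(C)(C)C)C(=O)[C@H](CC2(C)OCCO2)[C@@H]1/C=C/OC(=O)C=C(C)C | intermediate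
31 | (E)-2-{(5S,6S,7R)-2-(hydroxymethyl)-5-[(3R)-3-hydroxy-4-methylpent-4-en-1-yl]-5-methyl-1-oxo-7-(2-oxopropyl)cyclohept-2-en-6-yl}ethenyl 3-methylbut-2-enoate | C=C(C)[C@H](O)CC[C@@]1(C)CC=C(CO)C(=O)[C@H](CC(C)=O)[C@@H]1/C=C/OC(=O)C=C(C)C | target

**Totals**

Total steps: 25 (aldehyde 11: steps 1–9; nitroalkene 16: steps 10–12; union and elaboration: steps 13–25).
Longest linear sequence: 22 steps (steps 1–9, then 13–25).

**Three steps most likely to fail, each with a fallback**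

Step 13. The aldehyde carries a quaternary carbon next to the reacting CH2, so enamine formation and attack on a β-substituted nitroalkene may be slow. Fallback, from 11 back to 19: run the same (S)-catalysed Michael addition on nitroethylene (freshly made from 2-nitroethanol over phthalic anhydride; 3-nitrobenzoic acid co-catalyst), the most reactive and least hindered acceptor. Reduction in the flask with NaBH4 takes the γ-nitro aldehyde (2S)-2-[(4S,7R)-7-(TBSO)-4,8-dimethylnona-1,8-dien-4-yl]-4-nitrobutanal F1 on to the nitro alcohol (2S)-2-[(4S,7R)-7-(TBSO)-4,8-dimethylnona-1,8-dien-4-yl]-4-nitrobutan-1-ol F2. Oxidative Nef reaction and lactonisation under the conditions of step 14 give the β-substituted lactone (4S)-4-[(4S,7R)-7-(TBSO)-4,8-dimethylnona-1,8-dien-4-yl]oxolan-2-one F3. Its lithium enolate (LiN(iPr)2, THF, −78 °C) is alkylated by 3-bromo-2-methoxyprop-1-ene anti to the bulky quaternary substituent, giving the trans lactone (3R,4S)-3-(2-methoxyprop-2-en-1-yl)-4-[(4S,7R)-7-(TBSO)-4,8-dimethylnona-1,8-dien-4-yl]oxolan-2-one F4. Ethylene glycol with pyridinium p-toluenesulfonate in CH2Cl2 then converts the enol ether into the dioxolane, which is lactone 19. Here C6 comes from the catalyst and C7 from the trans-selective alkylation.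

Step 14. The oxidative Nef reaction may stall or be unclean next to the ketal and the alkenes. Fallback, from 18 back to 20, reductive instead of oxidative: SnCl2/PhSH/Et3N in MeCN at rt reduces the primary nitro group to the aldoxime (2S,3R)-2-[(4S,7R)-7-(TBSO)-4,8-dimethylnona-1,8-dien-4-yl]-4-(hydroxyimino)-3-[(2-methyl-1,3-dioxolan-2-yl)methyl]butan-1-ol F5. Buffered aqueous TiCl3/NH4OAc then cleaves the oxime to the hydroxy aldehyde, which closes to lactol 20, bypassing 19.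

Step 24. The copper-mediated coupling may give low conversion on this hindered, polyfunctional trifluoroborate. Fallback, from 27 back to 30, acylating an enol instead of coupling at boron: Ph3P=CHOMe (from the phosphonium chloride and KN(SiMe3)2, THF, −78 °C) converts aldehyde 27 into the enol ether (5S,6S,7R)-6-(2-methoxyethenyl)-5-methyl-5-[(3R)-3-(TBSO)-4-methylpent-4-en-1-yl]-2-[(TBSO)methyl]-7-[(2-methyl-1,3-dioxolan-2-yl)methyl]cyclohept-2-en-1-one F6. Hg(OAc)2 in aqueous THF followed by KI hydrolyses it to the homologous aldehyde (5S,6S,7R)-5-methyl-6-(2-oxoethyl)-5-[(3R)-3-(TBSO)-4-methylpent-4-en-1-yl]-2-[(TBSO)methyl]-7-[(2-methyl-1,3-dioxolan-2-yl)methyl]cyclohept-2-en-1-one F7. 3-Methylbut-2-enoic anhydride with Et3N and DMAP (CH2Cl2, 40 °C) O-acylates its enol to give 30, with the E isomer favoured by the bulky ring substituent and the Z isomer removed by chromatography.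

**Further compounds**

F1 | step 13 | (2S)-2-[(4S,7R)-7-(TBSO)-4,8-dimethylnona-1,8-dien-4-yl]-4-nitrobutanal | C=C(C)[C@H](O[Si](C)(C)C(C)(C)C)CC[C@@]([C@@H](C=O)CC[N+](=O)[O-])(C)CC=C
F2 | step 13 | (2S)-2-[(4S,7R)-7-(TBSO)-4,8-dimethylnona-1,8-dien-4-yl]-4-nitrobutan-1-ol | C=C(C)[C@H](O[Si](C)(C)C(C)(C)C)CC[C@@]([C@@H](CO)CC[N+](=O)[O-])(C)CC=C
F3 | step 13 | (4S)-4-[(4S,7R)-7-(TBSO)-4,8-dimethylnona-1,8-dien-4-yl]oxolan-2-one | C=C(C)[C@H](O[Si](C)(C)C(C)(C)C)CC[C@@]([C@H]1COC(=O)C1)(C)CC=C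
F4 | step 13 | (3R,4S)-3-(2-methoxyprop-2-en-1-yl)-4-[(4S,7R)-7-(TBSO)-4,8-dimethylnona-1,8-dien-4-yl]oxolan-2-one | C=C(C)[C@H](O[Si](C)(C)C(C)(C)C)CC[C@@]([C@H]1COC(=O)[C@@H]1CC(=C)OC)(C)CC=C
F5 | step 14 | (2S,3R)-2-[(4S,7R)-7-(TBSO)-4,8-dimethylnona-1,8-dien-4-yl]-4-(hydroxyimino)-3-[(2-methyl-1,3-dioxolan-2-yl)methyl]butan-1-ol | C=C(C)[C@H](O[Si](C)(C)C(C)(C)C)CC[C@@]([C@@H](CO)[C@H](C=NO)CC1(C)OCCO1)(C)CC=C
F6 | step 24 | (5S,6S,7R)-6-(2-methoxyethenyl)-5-methyl-5-[(3R)-3-(TBSO)-4-methylpent-4-en-1-yl]-2-[(TBSO)methyl]-7-[(2-methyl-1,3-dioxolan-2-yl)methyl]cyclohept-2-en-1-one (E/Z mixture) | C=C(C)[C@H](O[Si](C)(C)C(C)(C)C)CC[C@@]1(C)CC=C(CO[Si](C)(C)C(C)(C)C)C(=O)[C@H](CC2(C)OCCO2)[C@@H]1C=COC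
F7 | step 24 | (5S,6S,7R)-5-methyl-6-(2-oxoethyl)-5-[(3R)-3-(TBSO)-4-methylpent-4-en-1-yl]-2-[(TBSO)methyl]-7-[(2-methyl-1,3-dioxolan-2-yl)methyl]cyclohept-2-en-1-one | C=C(C)[C@H](O[Si](C)(C)C(C)(C)C)CC[C@@]1(C)CC=C(CO[Si](C)(C)C(C)(C)C)C(=O)[C@H](CC2(C)OCCO2)[C@@H]1CC=O
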